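**Plan**

- Retrosynthesis: cut the aryl–CH2 bond of the methylene bridge, giving acyl triketone 15 (used as Mannich base 22) and chromene 21. In the carbocyclic trione ring, cut the bond from one ring carbonyl carbon to the quaternary carbon, that is, undo a 1,2-acyl shift; this leads back to a spiro-epoxide on a five-membered ring.
- Enabling feature: in that six-membered ring the quaternary carbon C(CH3)(prenyl) lies between two ring carbonyl carbons (a 2,2-disubstituted 1,3-dione). A 2-alkylidenecyclopentanone oxide gives exactly this unit when its ring acyl carbon migrates to the exocyclic epoxide carbon, so the ring is carried as a cyclopentanone and enlarged by one carbon.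
- Forward order of rings: isoxazole fused to cyclopentanone (the isoxazole masks the isobutyryl-1,3-dione and marks one flank) → exocyclic tetrasubstituted alkene → oxirane → six-membered dione by ring expansion → isoxazole opened to the acyl triketone. Separately, the pyran ring of 21 arises by oxa-6π closure of an ortho-quinone methide. The CH2 bridge is made last.
- Stereochemistry: the only stereocentre comes from the epoxide carbon that carries CH3 and allyl. Its configuration is fixed by the (Z) alkene geometry and by a CBS-set carbinol that directs the epoxidation; the acyl shift transfers it with inversion, and the carbinol and spiro centres are then erased.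
- Helpers taken out later: allyl in place of prenyl (cross-metathesis), the isoxazole ring, the carbinol relay, one MOM group.

Key step: step 8

Assumption: the target is an enolised triketone and all its tautomers are one compound; the quaternary carbon is (S) in the tautomer drawn, and each intermediate is drawn in one convenient tautomer.

**Route**

Step 1
Reactants: 1 cyclopentane-1,3-dione; 2 2-methylpropanal oxime
Product: 5 3-(propan-2-yl)-5,6-dihydro-4H-cyclopenta[d][1,2]oxazol-4-one, via hydroximoyl chloride 3 (not isolated), via nitrile oxide 4 (not isolated)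
Conditions: 2, N-chlorosuccinimide, DMF, rt; then 1, Et3N, EtOH, 0 °C to rt
Reagents that add atoms: none
Why: the nitrile oxide released by base adds across the enol of the 1,3-dione (carbon to C2, oxygen to C3) and water is lost to give the 4-acylisoxazole, a 1,3-dipolar cycloaddition–dehydration that is standard for cyclic 1,3-diketones; no stereocentre is formed.

Step 2
Reactants: 5 isoxazole-fused cyclopentanone
Product: 6 (5Z)-5-(1-hydroxyethylidene)-3-(propan-2-yl)-5,6-dihydro-4H-cyclopenta[d][1,2]oxazol-4-one
Conditions: NaH (2.2 equiv), EtOAc, THF, 0 to 60 °C; aq. HCl work-up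
Reagents that add atoms: ethyl acetate CCOC(C)=O
Why: crossed Claisen condensation at C5, the only enolisable α-carbon of the ketone, driven by deprotonation of the β-diketone, which should rest as the chelated exocyclic enol.

Step 3
Reactants: 6 enolised 5-acetyl ketone
Product: 7 (1Z)-1-[4-oxo-3-(propan-2-yl)-4H-cyclopenta[d][1,2]oxazol-5(6H)-ylidene]ethyl trifluoromethanesulfonate
Conditions: Tf2O, aq. LiOH, toluene, 5 °C
Reagents that add atoms: trifluoromethanesulfonic anhydride O=S(=O)(OS(=O)(=O)C(F)(F)F)C(F)(F)F
Why: O-sulfonylation of the lithium-chelated β-diketonate at the exocyclic enolate oxygen (an exocyclic double bond is preferred on a five-membered ring) should give the (Z) enol triflate, with the triflate oxygen cis to the ring carbonyl as in the chelate.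

Step 4
Reactants: 7 (Z) enol triflate
Product: 8 (5Z)-5-(pent-4-en-2-ylidene)-3-(propan-2-yl)-5,6-dihydro-4H-cyclopenta[d][1,2]oxazol-4-one
Conditions: allylSnBu3, Pd(PPh3)4 (5 mol %), LiCl, THF, 60 °C
Reagents that add atoms: allyltributylstannane C=CC[Sn](CCCC)(CCCC)CCCC
Why: Stille coupling of an alkenyl triflate proceeds with retention of alkene geometry, so allyl ends cis to the ring carbonyl and CH3 cis to the ring CH2; the unsubstituted allyl group cannot give regioisomers.

Step 5
Reactants: 8 (Z) dienone
Product: 9 (4S,5Z)-5-(pent-4-en-2-ylidene)-3-(propan-2-yl)-5,6-dihydro-4H-cyclopenta[d][1,2]oxazol-4-ol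
Conditions: (S)-2-methyl-CBS-oxazaborolidine (20 mol %), catecholborane, toluene, −78 °C
Reagents that add atoms: none
Why: Corey–Bakshi–Shibata reduction, in which the oxazaborolidine should bind the carbonyl away from the fully substituted alkylidene flank (taken as the larger one) and deliver hydride to the face that gives the (4S) carbinol, while catecholborane at low temperature leaves the terminal alkene alone; the new stereocentre is catalyst-controlled.

Step 6
Reactants: 9 (4S) allylic alcohol
Product: 10 (4R,5S,3′R)-3′-methyl-3-(propan-2-yl)-3′-(prop-2-en-1-yl)-4,6-dihydrospiro[cyclopenta[d][1,2]oxazole-5,2′-oxiran]-4-ol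
Conditions: VO(acac)2 (5 mol %), t-BuOOH (decane), CH2Cl2, 0 °C
Reagents that add atoms: tert-butyl hydroperoxide CC(C)(C)OO
Why: hydroxyl-directed vanadium epoxidation delivers oxygen to the face of the tetrasubstituted allylic alkene syn to the OH, much faster than to the isolated terminal alkene; with the (Z) geometry this sets the epoxide carbon C3′ as (R) and the spiro carbon as (S).

Step 7
Reactants: 10 epoxy alcohol
Product: 11 (5R,3′R)-3′-methyl-3-(propan-2-yl)-3′-(prop-2-en-1-yl)spiro[cyclopenta[d][1,2]oxazole-5,2′-oxiran]-4(6H)-one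
Conditions: Pr4N[RuO4] (5 mol %), N-methylmorpholine N-oxide, 4 Å molecular sieves, CH2Cl2, rt
Reagents that add atoms: none
Why: Ley–Griffith oxidation of the secondary carbinol under neutral conditions should leave the acid-sensitive tetrasubstituted oxirane and the alkene untouched; the relay stereocentre at C4 is erased and C3′ is unchanged.

Step 8
Reactants: 11 spiro-epoxy ketone
Product: 12 (5S)-5-methyl-3-(propan-2-yl)-5-(prop-2-en-1-yl)-1,2-benzoxazole-4,6(5H,7H)-dione
Conditions: BF3·OEt2 (1.1 equiv), CH2Cl2, −78 to −30 °C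
Reagents that add atoms: none
Why: BF3 coordinates the oxirane oxygen and the C3′–O bond ionises while the ring acyl carbon C4 shifts from the spiro carbon C5 to C3′ and the oxygen left on C5 becomes the new ketone, a concerted 1,2-acyl shift of the Meinwald type in an α,β-epoxy ketone. The closest known reaction type is the Lewis-acid rearrangement of 2-alkylidenecycloalkanone oxides to ring-enlarged cycloalkane-1,3-diones (2-benzylidenecyclopentanone oxide to 2-phenylcyclohexane-1,3-dione, pulegone oxide to a 2,2-dimethylcycloheptane-1,3-dione). No ring is closed by cyclisation: the six-membered ring grows out of the cyclopentanone by insertion of the exocyclic carbon between C4 and C5, and the oxirane is opened. The new quaternary stereocentre is controlled by the configuration of C3′ alone, because the acyl group enters anti to the departing oxygen (inversion at the migration terminus); (3′R) in 11 should therefore give (5S) in 12 whatever the configuration of the spiro carbon, which ends as a carbonyl. The step needs C3′–O rather than C5–O cleavage (secured by the tertiary dialkyl carbon against a carbon α to the carbonyl), acyl rather than CH2 migration (secured by the higher migratory aptitude of the heteroaryl ketone carbonyl) and no alkene participation (secured by the terminal allyl group carried in place of prenyl and by the low temperature). The fused isoxazole keeps the two flanks of the new 1,3-dione different, so the stereocentre cannot be lost by tautomerism.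

Step 9
Reactants: 12 (5S) allyl dione
Product: 13 (5S)-5-methyl-5-(3-methylbut-2-en-1-yl)-3-(propan-2-yl)-1,2-benzoxazole-4,6(5H,7H)-dione
Conditions: 2-methylbut-2-ene (excess), second-generation Grubbs catalyst (H2IMes)(PCy3)Cl2Ru=CHPh (5 mol %), CH2Cl2, 40 °C
Reagents that add atoms: 2-methylbut-2-ene CC=C(C)C
Why: cross-metathesis of a terminal allyl group on a quaternary carbon with 2-methylbut-2-ene is a standard way to make a prenyl group; the stereocentre is not involved.

Step 10
Reactants: 13 (5S) prenyl dione
Product: 15 (4S)-3,5-dihydroxy-4-methyl-4-(3-methylbut-2-en-1-yl)-2-(2-methylpropanoyl)cyclohexa-2,5-dien-1-one, via enaminone 14 (not isolated)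
Conditions: Mo(CO)6, MeCN/H2O, 80 °C; then 1 M aq. HCl, THF, 45 °C
Reagents that add atoms: water O
Why: reductive N–O cleavage of the isoxazole by Mo(CO)6 gives the vinylogous amide without touching the alkene, and mild acid hydrolysis of its C=N unit should release the 2-acyl-1,3-dione (isoxazole as masked 1,3-dicarbonyl); the quaternary centre has no enolisable hydrogen.

Step 11
Reactants: 16 benzene-1,3,5-triol
Product: 17 2-methyl-1-(2,4,6-trihydroxyphenyl)propan-1-one
Conditions: 2-methylpropanoyl chloride, AlCl3, nitrobenzene/CS2, 0 to 50 °C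
Reagents that add atoms: 2-methylpropanoyl chloride CC(C)C(Cl)=O
Why: Friedel–Crafts acylation of phloroglucinol stops at the mono-ketone because the acyl group deactivates the ring.

Step 12
Reactants: 17 acylphloroglucinol
Product: 18 1-[2,6-dihydroxy-4-(methoxymethoxy)phenyl]-2-methylpropan-1-one
Conditions: MOMCl (1.05 equiv), iPr2NEt, CH2Cl2, 0 °C
Reagents that add atoms: chloromethyl methyl ether COCCl
Why: the para hydroxyl is the most acidic and is not hydrogen-bonded to the ketone, so mono-alkylation should occur there.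

Step 13
Reactants: 18 para-MOM ether
Product: 20 1-[7-hydroxy-5-(methoxymethoxy)-2,2-dimethyl-2H-chromen-8-yl]-2-methylpropan-1-one, via ortho-quinone methide 19 (not isolated)
Conditions: 3-methylbut-2-enal (1.1 equiv), ethylenediammonium diacetate (10 mol %), toluene, 110 °C
Reagents that add atoms: 3-methylbut-2-enal CC(C)=CC=O
Why: Knoevenagel-type condensation at the free ring carbon gives the ortho-quinone methide, which closes by oxa-6π electrocyclisation; with the para oxygen blocked only the oxygen ortho to the acyl group can close, which places the acyl group at C8.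

Step 14
Reactants: 20 MOM-protected chromene
Product: 21 1-(5,7-dihydroxy-2,2-dimethyl-2H-chromen-8-yl)-2-methylpropan-1-one
Conditions: 3 M aq. HCl, MeOH, 45 °C
Reagents that add atoms: none
Why: acid-catalysed methanolysis of the MOM acetal is routine in the presence of 2,2-dimethylchromenes under mild conditions.

Step 15
Reactants: 15 acyl triketone
Product: 22 (4S)-6-[(dimethylamino)methyl]-3,5-dihydroxy-4-methyl-4-(3-methylbut-2-en-1-yl)-2-(2-methylpropanoyl)cyclohexa-2,5-dien-1-one
Conditions: Me2NCH2NMe2 (1.1 equiv), CH2Cl2, 0 °C to rt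
Reagents that add atoms: bis(dimethylamino)methane CN(C)CN(C)C
Why: Mannich reaction of the acidic triketone with the aminal at C6, the only free nucleophilic ring carbon, as used for methylene-bridged acylphloroglucinols.

Step 16
Reactants: 22 Mannich base; 21 chromene
Product: 24 (4S)-6-{[5,7-dihydroxy-2,2-dimethyl-8-(2-methylpropanoyl)-2H-chromen-6-yl]methyl}-3,5-dihydroxy-4-methyl-4-(3-methylbut-2-en-1-yl)-2-(2-methylpropanoyl)cyclohexa-2,5-dien-1-one, via enone methide 23 (not isolated)
Conditions: dioxane, 90 °C, N2 stream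
Reagents that add atoms: none
Why: thermal loss of dimethylamine gives the 2-methylidene trione (the carbocyclic analogue of an ortho-quinone methide), which is captured in a conjugate Friedel–Crafts addition by C6 of 21, the only unsubstituted aromatic carbon; the quaternary stereocentre is untouched.

**Compound list**

1 | cyclopentane-1,3-dione | O=C1CCC(=O)C1 | starting material
2 | 2-methylpropanal oxime (isobutyraldoxime) | CC(C)C=NO | starting material
3 | N-hydroxy-2-methylpropanimidoyl chloride | CC(C)C(Cl)=NO | intermediate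
4 | 2-methylpropanenitrile oxide | CC(C)C#[N+][O-] | intermediate
5 | 3-(propan-2-yl)-5,6-dihydro-4H-cyclopenta[d][1,2]oxazol-4-one | CC(C)c1noc2c1C(=O)CC2 | intermediate
6 | (5Z)-5-(1-hydroxyethylidene)-3-(propan-2-yl)-5,6-dihydro-4H-cyclopenta[d][1,2]oxazol-4-one (chelated enol of the 5-acetyl ketone) | CC(C)c1noc2c1C(=O)/C(C2)=C(\O)C | intermediate
7 | (1Z)-1-[4-oxo-3-(propan-2-yl)-4H-cyclopenta[d][1,2]oxazol-5(6H)-ylidene]ethyl trifluoromethanesulfonate (triflate oxygen cis to the ring carbonyl) | CC(C)c1noc2c1C(=O)/C(C2)=C(\OS(=O)(=O)C(F)(F)F)C | intermediate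
8 | (5Z)-5-(pent-4-en-2-ylidene)-3-(propan-2-yl)-5,6-dihydro-4H-cyclopenta[d][1,2]oxazol-4-one (allyl cis to the carbonyl) | CC(C)c1noc2c1C(=O)/C(C2)=C(\CC=C)C | intermediate
9 | (4S,5Z)-5-(pent-4-en-2-ylidene)-3-(propan-2-yl)-5,6-dihydro-4H-cyclopenta[d][1,2]oxazol-4-ol | CC(C)c1noc2c1[C@@H](O)/C(C2)=C(\CC=C)C | intermediate
10 | (4R,5S,3′R)-3′-methyl-3-(propan-2-yl)-3′-(prop-2-en-1-yl)-4,6-dihydrospiro[cyclopenta[d][1,2]oxazole-5,2′-oxiran]-4-ol (oxirane oxygen cis to OH; C4 is arranged as in 9, its descriptor changes by priority only) | CC(C)c1noc2c1[C@@H](O)[C@]1(C2)O[C@]1(C)CC=C | intermediate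
11 | (5R,3′R)-3′-methyl-3-(propan-2-yl)-3′-(prop-2-en-1-yl)spiro[cyclopenta[d][1,2]oxazole-5,2′-oxiran]-4(6H)-one | CC(C)c1noc2c1C(=O)[C@]1(C2)O[C@]1(C)CC=C | intermediate
12 | (5S)-5-methyl-3-(propan-2-yl)-5-(prop-2-en-1-yl)-1,2-benzoxazole-4,6(5H,7H)-dione | CC(C)c1noc2c1C(=O)[C@@](C)(CC=C)C(=O)C2 | intermediate
13 | (5S)-5-methyl-5-(3-methylbut-2-en-1-yl)-3-(propan-2-yl)-1,2-benzoxazole-4,6(5H,7H)-dione | CC(C)c1noc2c1C(=O)[C@@](C)(CC=C(C)C)C(=O)C2 | intermediate
14 | (6S)-3-hydroxy-6-methyl-6-(3-methylbut-2-en-1-yl)-2-(2-methylpropanimidoyl)cyclohex-2-ene-1,5-dione (enaminone, one tautomer) | CC(C)=CC[C@@]1(C)C(=O)CC(O)=C(C(=N)C(C)C)C1=O | intermediate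
15 | (4S)-3,5-dihydroxy-4-methyl-4-(3-methylbut-2-en-1-yl)-2-(2-methylpropanoyl)cyclohexa-2,5-dien-1-one | CC(C)=CC[C@@]1(C)C(O)=CC(=O)C(C(=O)C(C)C)=C1O | intermediate
16 | benzene-1,3,5-triol (phloroglucinol) | Oc1cc(O)cc(O)c1 | starting material
17 | 2-methyl-1-(2,4,6-trihydroxyphenyl)propan-1-one | CC(C)C(=O)c1c(O)cc(O)cc1O | intermediate
18 | 1-[2,6-dihydroxy-4-(methoxymethoxy)phenyl]-2-methylpropan-1-one | CC(C)C(=O)c1c(O)cc(OCOC)cc1O | intermediate
19 | (6Z)-3-hydroxy-5-(methoxymethoxy)-6-(3-methylbut-2-en-1-ylidene)-2-(2-methylpropanoyl)cyclohexa-2,4-dien-1-one (ortho-quinone methide) | O=C1C(C(=O)C(C)C)=C(O)C=C(OCOC)/C1=C/C=C(C)C | intermediate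
20 | 1-[7-hydroxy-5-(methoxymethoxy)-2,2-dimethyl-2H-chromen-8-yl]-2-methylpropan-1-one | CC(C)C(=O)c1c(O)cc(OCOC)c2C=CC(C)(C)Oc12 | intermediate
21 | 1-(5,7-dihydroxy-2,2-dimethyl-2H-chromen-8-yl)-2-methylpropan-1-one | CC(C)C(=O)c1c(O)cc(O)c2C=CC(C)(C)Oc12 | intermediate
22 | (4S)-6-[(dimethylamino)methyl]-3,5-dihydroxy-4-methyl-4-(3-methylbut-2-en-1-yl)-2-(2-methylpropanoyl)cyclohexa-2,5-dien-1-one | CC(C)=CC[C@@]1(C)C(O)=C(CN(C)C)C(=O)C(C(=O)C(C)C)=C1O | intermediate
23 | (6R)-5-hydroxy-6-methyl-2-methylidene-6-(3-methylbut-2-en-1-yl)-4-(2-methylpropanoyl)cyclohex-4-ene-1,3-dione (enone methide; same spatial arrangement as 22, the descriptor changes by priority only) | CC(C)=CC[C@@]1(C)C(=O)C(=C)C(=O)C(C(=O)C(C)C)=C1O | intermediate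
24 | (4S)-6-{[5,7-dihydroxy-2,2-dimethyl-8-(2-methylpropanoyl)-2H-chromen-6-yl]methyl}-3,5-dihydroxy-4-methyl-4-(3-methylbut-2-en-1-yl)-2-(2-methylpropanoyl)cyclohexa-2,5-dien-1-one | CC(C)=CC[C@@]1(C)C(O)=C(Cc2c(O)c3c(c(C(=O)C(C)C)c2O)OC(C)(C)C=C3)C(=O)C(C(=O)C(C)C)=C1O | target

**Step count and risks**

Total step count: 16. Longest linear sequence: 12 steps (steps 1 to 10, then 15 and 16).

Steps most likely to fail:

Step 5. The carbonyl of 8 has two sp2 flanks that are both hindered (the isopropyl-bearing isoxazole and the alkylidene with its cis allyl group), so the oxazaborolidine may discriminate the two faces poorly. The fallback replaces asymmetric catalysis by a resolution; it sets out from 8 and comes back at 9. Luche reduction (NaBH4, CeCl3·7H2O, MeOH, 0 °C) would give the racemic (Z)-allylic alcohol F1. Esterification with (S)-2-methoxy-2-phenylacetic acid (DCC, DMAP, CH2Cl2) and chromatographic separation would give the ester of the (4S)-alcohol F2 beside the ester of the (4R)-alcohol F3. Saponification of F2 (LiOH, THF/H2O, 0 °C) returns 9.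

Step 8. The developing positive charge at the tertiary carbon may be lost by proton elimination to an allylic alcohol, the ring CH2 may migrate in place of the acyl carbon, or a free cation may erode the transfer of configuration. The fallback moves the 1,2-shift to the alcohol oxidation level, where a silyloxy-bearing carbon migrates under a bulky aluminium Lewis acid (rearrangement of an epoxy silyl ether); it sets out from 10 and comes back at 12. Silylation (TBSOTf, 2,6-lutidine, CH2Cl2, −78 °C) would give the epoxy silyl ether F4. MeAl(OC6H2-4-Br-2,6-tBu2)2 in CH2Cl2 at −78 °C should shift the silyloxy-bearing C4 anti to the oxirane C–O bond, with the same inversion at the migration terminus, to give the ring-enlarged silyloxy ketone F5. HF·pyridine (THF, 0 °C) would give the hydroxy ketone F6, and oxidation (Pr4N[RuO4], N-methylmorpholine N-oxide, CH2Cl2) returns 12.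

Step 10. The vinylogous amide may resist hydrolysis under mild acid, and stronger acid may hydrate the prenyl alkene or cyclise it onto an enol oxygen. The fallback installs the prenyl group only after the acid step; it sets out from 12 and comes back at 15. Mo(CO)6 in MeCN/H2O at 80 °C would give the allyl enaminone F7 (not isolated), and 2 M aq. HCl at 70 °C, which a terminal alkene tolerates, would give the allyl triketone F8. Cross-metathesis of F8 with 2-methylbut-2-ene (second-generation Hoveyda–Grubbs catalyst (H2IMes)Cl2Ru=CH(C6H4-2-OiPr), CH2Cl2, 40 °C) returns 15.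

Further compounds
F1 | step 5 | (5Z)-5-(pent-4-en-2-ylidene)-3-(propan-2-yl)-5,6-dihydro-4H-cyclopenta[d][1,2]oxazol-4-ol, racemic | CC(C)c1noc2c1C(O)/C(C2)=C(\CC=C)C
F2 | step 5 | (4S,5Z)-5-(pent-4-en-2-ylidene)-3-(propan-2-yl)-5,6-dihydro-4H-cyclopenta[d][1,2]oxazol-4-yl (2S)-2-methoxy-2-phenylacetate | CC(C)c1noc2c1[C@@H](OC(=O)[C@@H](OC)c1ccccc1)/C(C2)=C(\CC=C)C
F3 | step 5 | (4R,5Z)-5-(pent-4-en-2-ylidene)-3-(propan-2-yl)-5,6-dihydro-4H-cyclopenta[d][1,2]oxazol-4-yl (2S)-2-methoxy-2-phenylacetate | CC(C)c1noc2c1[C@H](OC(=O)[C@@H](OC)c1ccccc1)/C(C2)=C(\CC=C)C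
F4 | step 8 | (4R,5S,3′R)-4-[(tert-butyldimethylsilyl)oxy]-3′-methyl-3-(propan-2-yl)-3′-(prop-2-en-1-yl)-4,6-dihydrospiro[cyclopenta[d][1,2]oxazole-5,2′-oxirane] | CC(C)c1noc2c1[C@@H](O[Si](C)(C)C(C)(C)C)[C@]1(C2)O[C@]1(C)CC=C
F5 | step 8 | (4R,5R)-4-[(tert-butyldimethylsilyl)oxy]-5-methyl-3-(propan-2-yl)-5-(prop-2-en-1-yl)-4,5-dihydro-1,2-benzoxazol-6(7H)-one | CC(C)c1noc2c1[C@@H](O[Si](C)(C)C(C)(C)C)[C@@](C)(CC=C)C(=O)C2
F6 | step 8 | (4R,5R)-4-hydroxy-5-methyl-3-(propan-2-yl)-5-(prop-2-en-1-yl)-4,5-dihydro-1,2-benzoxazol-6(7H)-one | CC(C)c1noc2c1[C@@H](O)[C@@](C)(CC=C)C(=O)C2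
F7 | step 10 | (6S)-3-hydroxy-6-methyl-2-(2-methylpropanimidoyl)-6-(prop-2-en-1-yl)cyclohex-2-ene-1,5-dione (enaminone, one tautomer) | C=CC[C@@]1(C)C(=O)CC(O)=C(C(=N)C(C)C)C1=O
F8 | step 10 | (4S)-3,5-dihydroxy-4-methyl-2-(2-methylpropanoyl)-4-(prop-2-en-1-yl)cyclohexa-2,5-dien-1-one | C=CC[C@@]1(C)C(O)=CC(=O)C(C(=O)C(C)C)=C1O
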